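**Retrosynthetic overview**

1. The route rests on the alkene C7a=C8a of the seven-membered ring. C7a (bearing the 4-hydroxyphenyl group) sits on carbon b6 of the central ring C and C8a on carbon a1 of benzo ring B. These two aryl carbons are already tied five atoms apart through the sp3 methine C8b (b6–b1–C8b–a6–a1), so one aryl(silyl)alkyne can supply both alkene carbons.
2. Target <= BBr3 demethylation and protodesilylation <= 8a-silyl cycloheptene <= key annulation (C7a–b6 by carbopalladation, C8a–a1 by C–H vinylation) of the bis(dihydrobenzofuran) aryl iodide (iodine on b6) with 1-(4-methoxyphenyl)-2-(trimethylsilyl)ethyne.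
3. Aryl iodide <= acid equilibration of both O–CH(Ar) centres to trans <= ring B dihydrofuran by rhodium-carbene insertion into a benzylic ether C–H <= diaryl ketone from the ring C aldehyde and a ring B aryl Grignard reagent.
4. Ring C aldehyde <= ring C dihydrofuran by the same insertion with the antipodal catalyst <= diaryl ketone built on 3-fluoro-5-methoxybenzaldehyde: iodine placed on b6 at the outset (para to OMe), the b4 ketone by lithiation between F and OMe, the b5 benzylic ether by SNAr of fluoride.
5. Rings form in the order: dihydrofuran on ring C, dihydrofuran on ring B, cycloheptene last.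

Key step: step 14

Atom labels: ring C (central resorcinol ring) has C8b on b1, H on b2, OMe on b3, C3' on b4, the furan oxygen on b5 and iodine (later C7a) on b6. Ring B (benzo ring of the second dihydrobenzofuran) has C8b on a6, the furan oxygen on a5, OMe on a3 and H (later C8a) on a1. C2'/C3' and C7b/C8b are the O–CH(Ar) and Ar2CH carbons of the dihydrofurans fused to ring C and ring B. Rh2(PTAD)4 is Rh2[(1-adamantyl)(phthalimido)acetate]4.

Assumption: the facial sense of the two Rh2(PTAD)4 antipodes is taken as written in steps 6 and 12; should the insertions run with the opposite sense, the two antipodes are exchanged and nothing else changes.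

**Route**

Step 1
Reactants: 1 3-fluoro-5-methoxybenzaldehyde
Product: 2 3-fluoro-2-iodo-5-methoxybenzaldehyde
Conditions: NIS, CF3CO2H, MeCN, rt
Reagents that add atoms: N-iodosuccinimide, O=C1CCC(=O)N1I
Why: Electrophilic aromatic iodination: the methoxy group is the strongest director on the ring, so its para position (C2, between F and CHO) should be iodinated in preference to the two positions ortho to it, as in the halogenation of 3-alkoxybenzaldehydes.

Step 2
Reactants: 2 3-fluoro-2-iodo-5-methoxybenzaldehyde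
Product: 3 2-(3-fluoro-2-iodo-5-methoxyphenyl)-1,3-dioxolane
Conditions: HOCH2CH2OH, p-TsOH (cat.), toluene, reflux, Dean–Stark
Reagents that add atoms: ethylene glycol, OCCO
Why: Acid-catalysed acetalisation with azeotropic removal of water masks the formyl group against the organolithium, alkoxide and hydrazine steps that follow.

Step 3
Reactants: 3 2-(3-fluoro-2-iodo-5-methoxyphenyl)-1,3-dioxolane; 4 N,3,5-trimethoxy-N-methylbenzamide
Product: 6 [4-(1,3-dioxolan-2-yl)-2-fluoro-3-iodo-6-methoxyphenyl](3,5-dimethoxyphenyl)methanone, via aryllithium 5 (not isolated)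
Conditions: LiN(i-Pr)2, THF, −78 °C; then 4, −78 to −40 °C; H2O
Reagents that add atoms: none
Why: Directed ortho-lithiation followed by Weinreb ketone synthesis: the amide base removes the most acidic proton, the one flanked by F and OMe, without touching the C–I bond at −78 °C, and the aryllithium acylates the N-methoxy-N-methylamide through a chelated adduct that releases the ketone only on work-up.

Step 4
Reactants: 6 [4-(1,3-dioxolan-2-yl)-2-fluoro-3-iodo-6-methoxyphenyl](3,5-dimethoxyphenyl)methanone; 7 (4-methoxyphenyl)methanol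
Product: 9 (3,5-dimethoxyphenyl){4-(1,3-dioxolan-2-yl)-3-iodo-6-methoxy-2-[(4-methoxyphenyl)methoxy]phenyl}methanone, via sodium alkoxide 8 (not isolated)
Conditions: 7, NaH, DMF, 0 °C; then 6, 0 to 60 °C
Reagents that add atoms: none
Why: Nucleophilic aromatic substitution by addition–elimination: fluoride, ortho to the activating aroyl group and the only good leaving group for this mechanism, is displaced by the benzylic alkoxide, which fixes the future furan oxygen on b5 next to the iodine.

Step 5
Reactants: 9 (3,5-dimethoxyphenyl){4-(1,3-dioxolan-2-yl)-3-iodo-6-methoxy-2-[(4-methoxyphenyl)methoxy]phenyl}methanone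
Product: 10 hydrazone of 9 (C=N–NH2 in place of C=O, E/Z mixture)
Conditions: N2H4·H2O (excess), AcOH (cat.), n-BuOH, 110 °C
Reagents that add atoms: hydrazine, NN
Why: Condensation of the ketone with hydrazine to the N-unsubstituted hydrazone (either C=N geometry serves); the doubly ortho-substituted carbonyl needs excess reagent and heat, which acetal, aryl iodide and ethers should survive in this basic medium.

Step 6
Reactants: 10 hydrazone of 9
Product: 12 (2S,3R)-3-(3,5-dimethoxyphenyl)-6-(1,3-dioxolan-2-yl)-7-iodo-4-methoxy-2-(4-methoxyphenyl)-2,3-dihydro-1-benzofuran (2,3-cis), via diazo compound 11 (not isolated)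
Conditions: MnO2, CH2Cl2, rt; filter; Rh2(R-PTAD)4 (1 mol%), CH2Cl2, −20 °C to rt
Reagents that add atoms: none
Why: Oxidation of the hydrazone gives the diaryldiazomethane, and its rhodium donor/donor carbene inserts 1,5 into the hydridic benzylic ether C–H rather than into the methoxy C–H; the chiral carboxylate ligands should set C3' as R, and the stepwise hydride shift and ring closure should deliver the kinetic 2,3-cis isomer, which makes C2' S.

Step 7
Reactants: 12 (2S,3R)-3-(3,5-dimethoxyphenyl)-6-(1,3-dioxolan-2-yl)-7-iodo-4-methoxy-2-(4-methoxyphenyl)-2,3-dihydro-1-benzofuran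
Product: 13 (2S,3R)-3-(3,5-dimethoxyphenyl)-7-iodo-4-methoxy-2-(4-methoxyphenyl)-2,3-dihydro-1-benzofuran-6-carbaldehyde (2,3-cis)
Conditions: HCl (1 M aq.), THF, rt to 40 °C
Reagents that add atoms: water, O
Why: Acetal hydrolysis in dilute aqueous acid, which should be too weak to ionise the benzylic C2'–O bond, so that both stereocentres are carried through unchanged.

Step 8
Reactants: 14 2-bromo-5-methoxyphenol; 15 1-(chloromethyl)-4-methoxybenzene
Product: 16 1-bromo-4-methoxy-2-[(4-methoxyphenyl)methoxy]benzene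
Conditions: K2CO3, DMF, 60 °C
Reagents that add atoms: none
Why: Williamson ether synthesis on the phenoxide with a reactive benzylic chloride.

Step 9
Reactants: 13 (2S,3R)-3-(3,5-dimethoxyphenyl)-7-iodo-4-methoxy-2-(4-methoxyphenyl)-2,3-dihydro-1-benzofuran-6-carbaldehyde; 16 1-bromo-4-methoxy-2-[(4-methoxyphenyl)methoxy]benzene
Product: 18 [(2S,3R)-3-(3,5-dimethoxyphenyl)-7-iodo-4-methoxy-2-(4-methoxyphenyl)-2,3-dihydro-1-benzofuran-6-yl]{4-methoxy-2-[(4-methoxyphenyl)methoxy]phenyl}methanol (both carbinol epimers), via Grignard reagent 17 (not isolated)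
Conditions: 16, Mg, THF, reflux; then 13, THF, −40 to 0 °C; H2O
Reagents that add atoms: none
Why: Grignard addition: the arylmagnesium bromide adds to the formyl group much faster than it exchanges with the aryl iodide at low temperature; the carbinol centre is formed without control and is erased in step 10.

Step 10
Reactants: 18 diaryl carbinol
Product: 19 [(2S,3R)-3-(3,5-dimethoxyphenyl)-7-iodo-4-methoxy-2-(4-methoxyphenyl)-2,3-dihydro-1-benzofuran-6-yl]{4-methoxy-2-[(4-methoxyphenyl)methoxy]phenyl}methanone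
Conditions: Dess–Martin periodinane, CH2Cl2, rt
Reagents that add atoms: none
Why: Dess–Martin oxidation of the diaryl carbinol to the ketone under near-neutral conditions that leave the aryl iodide, the benzylic ether and both dihydrofuran stereocentres alone.

Step 11
Reactants: 19 diaryl ketone
Product: 20 hydrazone of 19 (C=N–NH2 in place of C=O, E/Z mixture)
Conditions: N2H4·H2O (excess), AcOH (cat.), EtOH, 80 °C
Reagents that add atoms: hydrazine, NN
Why: Hydrazone formation as in step 5; here the carbonyl has only one ortho substituent on each ring, so milder heating should do.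

Step 12
Reactants: 20 hydrazone of 19
Product: 22 (2S,3R)-3-(3,5-dimethoxyphenyl)-7-iodo-4-methoxy-6-[(2R,3R)-6-methoxy-2-(4-methoxyphenyl)-2,3-dihydro-1-benzofuran-3-yl]-2-(4-methoxyphenyl)-2,3-dihydro-1-benzofuran (both rings 2,3-cis), via diazo compound 21 (not isolated)
Conditions: MnO2, CH2Cl2, rt; filter; Rh2(S-PTAD)4 (1 mol%), CH2Cl2, −20 °C to rt
Reagents that add atoms: none
Why: Oxidation to the diazo compound and rhodium donor/donor carbene 1,5 C–H insertion as in step 6, now into the benzylic ether CH2 on ring B; the antipodal catalyst should control the new ring against the remote centres, setting C8b as R (sequence rule with iodine on b6) and, through the kinetic cis closure, C7b as R.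

Step 13
Reactants: 22 bis(cis-dihydrobenzofuran) aryl iodide
Product: 23 (2R,3R)-3-(3,5-dimethoxyphenyl)-7-iodo-4-methoxy-6-[(2S,3R)-6-methoxy-2-(4-methoxyphenyl)-2,3-dihydro-1-benzofuran-3-yl]-2-(4-methoxyphenyl)-2,3-dihydro-1-benzofuran (both rings 2,3-trans)
Conditions: CF3CO2H, CH2Cl2, 0 °C to rt
Reagents that add atoms: none
Why: Acid-mediated epimerisation: reversible heterolysis of each benzylic C–O bond gives a 4-methoxyphenyl-stabilised cation next to its own phenol, and reclosure funnels both rings to the more stable 2,3-trans isomers (C2' becomes R, C7b becomes S) while C3' and C8b are not touched.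

Step 14
Reactants: 23 bis(trans-dihydrobenzofuran) aryl iodide; 24 trimethyl[(4-methoxyphenyl)ethynyl]silane
Product: 25 8a-(trimethylsilyl) hepta-O-methyl ether of the target (cycloheptene closed, SiMe3 on C8a)
Conditions: Pd(OAc)2 (10 mol%), PPh3 (20 mol%), CsOPiv (2 equiv), 24 (2 equiv), DMF, 110 °C
Reagents that add atoms: none
Why: Zerovalent palladium, formed from Pd(OAc)2 and PPh3, inserts into the C–I bond on b6; syn-carbopalladation of 24 then puts ring C on the anisyl-bearing carbon (C7a–b6) and palladium on the silyl-bearing carbon, cis to ring C; pivalate-assisted concerted metalation–deprotonation of a1–H gives an eight-membered palladacycle, and reductive elimination forms C8a–a1. The closest known reaction type is the Larock-type annulation of internal alkynes by aryl iodides that ends in aryl C–H vinylation (phenanthrenes from 2-iodobiaryls), together with its [5+2] variants that close seven-membered rings. The cycloheptene is closed in a formal [5+2] mode: intermolecular carbopalladation first, then intramolecular C–H vinylation across the C8b hinge. No stereocentre is formed, and the four existing ones are spectators under the weakly basic conditions. The step needs alkyne regiochemistry, which the silyl group secures because the bulkier alkyne end goes next to palladium, and it needs site selectivity for a1–H, which the substrate secures because the other position ortho to a6 carries oxygen, ring C has no hydrogen ortho to b6, and the anisyl group on C7a is trans to palladium.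

Step 15
Reactants: 25 8a-silyl cycloheptene
Product: 26 hepta-O-methyl ether of the target
Conditions: CF3CO2H, CH2Cl2, 0 °C to rt
Reagents that add atoms: none
Why: Protodesilylation of the vinylsilane by electrophilic ipso substitution: protonation at the silicon-bearing C8a gives the C7a cation, stabilised by two aryl groups and the β-silicon, which then loses the silyl group to trifluoroacetate.

Step 16
Reactants: 26 hepta-O-methyl ether of the target
Product: 27 CNP0325907.1
Conditions: BBr3 (excess), CH2Cl2, −78 °C to rt; H2O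
Reagents that add atoms: none
Why: Lewis-acid cleavage of the seven aryl methyl ethers: bromide attacks the methyl group of each BBr3–ether adduct in an SN2 step and the aryl borates are hydrolysed on work-up; reversible opening of a dihydrofuran ring, if it occurs, should return the trans isomer already present.

**Compound list**

1 | 3-fluoro-5-methoxybenzaldehyde | COc1cc(F)cc(C=O)c1 | starting material
2 | 3-fluoro-2-iodo-5-methoxybenzaldehyde | COc1cc(F)c(I)c(C=O)c1 | intermediate
3 | 2-(3-fluoro-2-iodo-5-methoxyphenyl)-1,3-dioxolane | COc1cc(F)c(I)c(C2OCCO2)c1 | intermediate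
4 | N,3,5-trimethoxy-N-methylbenzamide | COc1cc(OC)cc(c1)C(=O)N(C)OC | starting material
5 | [4-(1,3-dioxolan-2-yl)-2-fluoro-3-iodo-6-methoxyphenyl]lithium (not isolated) | COc1cc(C2OCCO2)c(I)c(F)c1[Li] | intermediate
6 | [4-(1,3-dioxolan-2-yl)-2-fluoro-3-iodo-6-methoxyphenyl](3,5-dimethoxyphenyl)methanone | COc1cc(C2OCCO2)c(I)c(F)c1C(=O)c1cc(OC)cc(OC)c1 | intermediate
7 | (4-methoxyphenyl)methanol | COc1ccc(CO)cc1 | starting material
8 | sodium (4-methoxyphenyl)methanolate (not isolated) | COc1ccc(C[O-])cc1.[Na+] | intermediate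
9 | (3,5-dimethoxyphenyl){4-(1,3-dioxolan-2-yl)-3-iodo-6-methoxy-2-[(4-methoxyphenyl)methoxy]phenyl}methanone | COc1ccc(COc2c(I)c(C3OCCO3)cc(OC)c2C(=O)c2cc(OC)cc(OC)c2)cc1 | intermediate
10 | hydrazone of 9 (E/Z mixture) | COc1ccc(COc2c(I)c(C3OCCO3)cc(OC)c2C(=NN)c2cc(OC)cc(OC)c2)cc1 | intermediate
11 | 2-{4-[diazo(3,5-dimethoxyphenyl)methyl]-2-iodo-5-methoxy-3-[(4-methoxyphenyl)methoxy]phenyl}-1,3-dioxolane (not isolated) | COc1ccc(COc2c(I)c(C3OCCO3)cc(OC)c2C(=[N+]=[N-])c2cc(OC)cc(OC)c2)cc1 | intermediate
12 | (2S,3R)-3-(3,5-dimethoxyphenyl)-6-(1,3-dioxolan-2-yl)-7-iodo-4-methoxy-2-(4-methoxyphenyl)-2,3-dihydro-1-benzofuran (2,3-cis) | C1COC(O1)c1cc(OC)c2c(c1I)O[C@H](c1ccc(OC)cc1)[C@@H]2c1cc(OC)cc(OC)c1 | intermediate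
13 | (2S,3R)-3-(3,5-dimethoxyphenyl)-7-iodo-4-methoxy-2-(4-methoxyphenyl)-2,3-dihydro-1-benzofuran-6-carbaldehyde (2,3-cis) | O=Cc1cc(OC)c2c(c1I)O[C@H](c1ccc(OC)cc1)[C@@H]2c1cc(OC)cc(OC)c1 | intermediate
14 | 2-bromo-5-methoxyphenol | COc1ccc(Br)c(O)c1 | starting material
15 | 1-(chloromethyl)-4-methoxybenzene | COc1ccc(CCl)cc1 | starting material
16 | 1-bromo-4-methoxy-2-[(4-methoxyphenyl)methoxy]benzene | COc1ccc(COc2cc(OC)ccc2Br)cc1 | intermediate
17 | {4-methoxy-2-[(4-methoxyphenyl)methoxy]phenyl}magnesium bromide (not isolated) | COc1ccc(COc2cc(OC)ccc2[Mg]Br)cc1 | intermediate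
18 | [(2S,3R)-3-(3,5-dimethoxyphenyl)-7-iodo-4-methoxy-2-(4-methoxyphenyl)-2,3-dihydro-1-benzofuran-6-yl]{4-methoxy-2-[(4-methoxyphenyl)methoxy]phenyl}methanol (both carbinol epimers) | OC(c1ccc(OC)cc1OCc1ccc(OC)cc1)c1cc(OC)c2c(c1I)O[C@H](c1ccc(OC)cc1)[C@@H]2c1cc(OC)cc(OC)c1 | intermediate
19 | [(2S,3R)-3-(3,5-dimethoxyphenyl)-7-iodo-4-methoxy-2-(4-methoxyphenyl)-2,3-dihydro-1-benzofuran-6-yl]{4-methoxy-2-[(4-methoxyphenyl)methoxy]phenyl}methanone | O=C(c1ccc(OC)cc1OCc1ccc(OC)cc1)c1cc(OC)c2c(c1I)O[C@H](c1ccc(OC)cc1)[C@@H]2c1cc(OC)cc(OC)c1 | intermediate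
20 | hydrazone of 19 (E/Z mixture) | NN=C(c1ccc(OC)cc1OCc1ccc(OC)cc1)c1cc(OC)c2c(c1I)O[C@H](c1ccc(OC)cc1)[C@@H]2c1cc(OC)cc(OC)c1 | intermediate
21 | (2S,3R)-6-(diazo{4-methoxy-2-[(4-methoxyphenyl)methoxy]phenyl}methyl)-3-(3,5-dimethoxyphenyl)-7-iodo-4-methoxy-2-(4-methoxyphenyl)-2,3-dihydro-1-benzofuran (not isolated) | [N-]=[N+]=C(c1ccc(OC)cc1OCc1ccc(OC)cc1)c1cc(OC)c2c(c1I)O[C@H](c1ccc(OC)cc1)[C@@H]2c1cc(OC)cc(OC)c1 | intermediate
22 | (2S,3R)-3-(3,5-dimethoxyphenyl)-7-iodo-4-methoxy-6-[(2R,3R)-6-methoxy-2-(4-methoxyphenyl)-2,3-dihydro-1-benzofuran-3-yl]-2-(4-methoxyphenyl)-2,3-dihydro-1-benzofuran (both rings 2,3-cis) | c1cc(OC)cc4c1[C@H](c3cc(OC)c5c(c3I)O[C@H](c2ccc(OC)cc2)[C@@H]5c2cc(OC)cc(OC)c2)[C@H](c2ccc(OC)cc2)O4 | intermediate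
23 | (2R,3R)-3-(3,5-dimethoxyphenyl)-7-iodo-4-methoxy-6-[(2S,3R)-6-methoxy-2-(4-methoxyphenyl)-2,3-dihydro-1-benzofuran-3-yl]-2-(4-methoxyphenyl)-2,3-dihydro-1-benzofuran (both rings 2,3-trans) | c1cc(OC)cc4c1[C@H](c3cc(OC)c5c(c3I)O[C@@H](c2ccc(OC)cc2)[C@@H]5c2cc(OC)cc(OC)c2)[C@@H](c2ccc(OC)cc2)O4 | intermediate
24 | trimethyl[(4-methoxyphenyl)ethynyl]silane | COc1ccc(C#C[Si](C)(C)C)cc1 | starting material
25 | 8a-(trimethylsilyl) hepta-O-methyl ether of 27 (SiMe3 on C8a of the cycloheptene) | COc1ccc(C2=C([Si](C)(C)C)c3cc(OC)cc4c3[C@H](c3cc(OC)c5c(c32)O[C@@H](c2ccc(OC)cc2)[C@@H]5c2cc(OC)cc(OC)c2)[C@@H](c2ccc(OC)cc2)O4)cc1 | intermediate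
26 | hepta-O-methyl ether of 27 | COc1ccc(C2=Cc3cc(OC)cc4c3[C@H](c3cc(OC)c5c(c32)O[C@@H](c2ccc(OC)cc2)[C@@H]5c2cc(OC)cc(OC)c2)[C@@H](c2ccc(OC)cc2)O4)cc1 | intermediate
27 | CNP0325907.1 | Oc1ccc(C2=Cc3cc(O)cc4c3[C@H](c3cc(O)c5c(c32)O[C@@H](c2ccc(O)cc2)[C@@H]5c2cc(O)cc(O)c2)[C@@H](c2ccc(O)cc2)O4)cc1 | target

**Step count and risks**

Total steps: 16. Longest linear sequence: 15 steps (1 to 27 through steps 1–7 and 9–16; step 8 is a one-step side branch).

Steps most likely to fail:

1. Step 14. The arylpalladium is flanked on both sides and must add to a bulky silylalkyne. The resulting alkenylpalladium carries silicon on the metal-bearing carbon and has to reach a1–H through an eight-membered palladacycle. Protodepalladation to the open vinylsilane, a second alkyne insertion, or palladation of the C8b–H bond (leading to an indene) may outrun the closure. The fallback removes the intermolecular carbopalladation and the silyl group and closes the ring by a stepwise cross-coupling and intramolecular direct alkenylation sequence. It sets out from 23. Iodine–magnesium exchange with i-PrMgCl·LiCl and acylation with N,4-dimethoxy-N-methylbenzamide should give [(2R,3R)-3-(3,5-dimethoxyphenyl)-4-methoxy-6-[(2S,3S)-6-methoxy-2-(4-methoxyphenyl)-2,3-dihydro-1-benzofuran-3-yl]-2-(4-methoxyphenyl)-2,3-dihydro-1-benzofuran-7-yl](4-methoxyphenyl)methanone F1. Ramirez olefination (CBr4, PPh3, toluene, heat) should convert it into (2R,3R)-7-[2,2-dibromo-1-(4-methoxyphenyl)ethenyl]-3-(3,5-dimethoxyphenyl)-4-methoxy-6-[(2S,3S)-6-methoxy-2-(4-methoxyphenyl)-2,3-dihydro-1-benzofuran-3-yl]-2-(4-methoxyphenyl)-2,3-dihydro-1-benzofuran F2, in which one C–Br bond is cis to ring C whatever the alkene geometry. Pd(OAc)2, PCy3·HBF4, K2CO3 and PivOH in DMA should then insert into that bond and close the ring by intramolecular direct C–H alkenylation at a1, giving the 8a-bromo analogue of 25 (Br on C8a in place of SiMe3) F3. Hydrodebromination (Pd(PPh3)4, HCO2Na, DMF) comes back to the route at 26.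

2. Step 6. The diazo carbon is flanked by two ortho oxygen substituents. Loss of dinitrogen at the bulky rhodium carboxylate may therefore be slow, with azine formation and carbene dimerisation taking over, and the chiral pocket may discriminate the two carbene faces poorly. The fallback gives up catalyst control and sets out from 10. Oxidation as before and insertion with the small achiral Rh2(OAc)4 should give the racemic cis product, that is 12 together with its enantiomer (2R,3S)-3-(3,5-dimethoxyphenyl)-6-(1,3-dioxolan-2-yl)-7-iodo-4-methoxy-2-(4-methoxyphenyl)-2,3-dihydro-1-benzofuran F4. Preparative chromatography on a chiral stationary phase then comes back to the route at 12.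

3. Step 4. The aroyl group is twisted out of the plane of ring C by its two ortho substituents, so the Meisenheimer adduct is only weakly stabilised. The alkoxide may instead add to the carbonyl and cleave the ketone (Haller–Bauer-type C–C cleavage) or reduce it by hydride transfer. The fallback moves the substitution to a coplanar, more activating formyl group and sets out from 3. Lithiation to 5 as in step 3 and quenching with DMF should give 4-(1,3-dioxolan-2-yl)-2-fluoro-3-iodo-6-methoxybenzaldehyde F5. SNAr with alkoxide 8 should give 4-(1,3-dioxolan-2-yl)-3-iodo-6-methoxy-2-[(4-methoxyphenyl)methoxy]benzaldehyde F6. Addition of purchased 3,5-dimethoxyphenylmagnesium bromide solution should give (3,5-dimethoxyphenyl){4-(1,3-dioxolan-2-yl)-3-iodo-6-methoxy-2-[(4-methoxyphenyl)methoxy]phenyl}methanol F7. Dess–Martin oxidation comes back to the route at 9.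

Further compounds
F1 | step 14 | [(2R,3R)-3-(3,5-dimethoxyphenyl)-4-methoxy-6-[(2S,3S)-6-methoxy-2-(4-methoxyphenyl)-2,3-dihydro-1-benzofuran-3-yl]-2-(4-methoxyphenyl)-2,3-dihydro-1-benzofuran-7-yl](4-methoxyphenyl)methanone | c1cc(OC)cc4c1[C@H](c3cc(OC)c5c(c3C(=O)c6ccc(OC)cc6)O[C@@H](c2ccc(OC)cc2)[C@@H]5c2cc(OC)cc(OC)c2)[C@@H](c2ccc(OC)cc2)O4
F2 | step 14 | (2R,3R)-7-[2,2-dibromo-1-(4-methoxyphenyl)ethenyl]-3-(3,5-dimethoxyphenyl)-4-methoxy-6-[(2S,3S)-6-methoxy-2-(4-methoxyphenyl)-2,3-dihydro-1-benzofuran-3-yl]-2-(4-methoxyphenyl)-2,3-dihydro-1-benzofuran | c1cc(OC)cc4c1[C@H](c3cc(OC)c5c(c3C(=C(Br)Br)c6ccc(OC)cc6)O[C@@H](c2ccc(OC)cc2)[C@@H]5c2cc(OC)cc(OC)c2)[C@@H](c2ccc(OC)cc2)O4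
F3 | step 14 | 8a-bromo analogue of 25 (Br on C8a in place of SiMe3) | COc1ccc(C2=C(Br)c3cc(OC)cc4c3[C@H](c3cc(OC)c5c(c32)O[C@@H](c2ccc(OC)cc2)[C@@H]5c2cc(OC)cc(OC)c2)[C@@H](c2ccc(OC)cc2)O4)cc1
F4 | step 6 | (2R,3S)-3-(3,5-dimethoxyphenyl)-6-(1,3-dioxolan-2-yl)-7-iodo-4-methoxy-2-(4-methoxyphenyl)-2,3-dihydro-1-benzofuran (enantiomer of 12, formed with it in the racemate) | C1COC(O1)c1cc(OC)c2c(c1I)O[C@@H](c1ccc(OC)cc1)[C@H]2c1cc(OC)cc(OC)c1
F5 | step 4 | 4-(1,3-dioxolan-2-yl)-2-fluoro-3-iodo-6-methoxybenzaldehyde | COc1cc(C2OCCO2)c(I)c(F)c1C=O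
F6 | step 4 | 4-(1,3-dioxolan-2-yl)-3-iodo-6-methoxy-2-[(4-methoxyphenyl)methoxy]benzaldehyde | COc1ccc(COc2c(I)c(C3OCCO3)cc(OC)c2C=O)cc1
F7 | step 4 | (3,5-dimethoxyphenyl){4-(1,3-dioxolan-2-yl)-3-iodo-6-methoxy-2-[(4-methoxyphenyl)methoxy]phenyl}methanol | COc1ccc(COc2c(I)c(C3OCCO3)cc(OC)c2C(O)c2cc(OC)cc(OC)c2)cc1
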